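## Retrosynthetic overview

- The α-hydroxy-α-benzyl butanolide is opened retrosynthetically by a 1,2-benzyl shift (benzilic-ester/α-ketol type). Its precursor is the isomeric 2-benzyl-2-hydroxy-4-aroylfuran-3-one hemiketal, which is the hydrate of a 2-benzylidene-4-aroyl-dihydrofuran-3-one.
- The benzylidene furanone comes from a boron-templated, curcumin-type condensation of the aromatic aldehyde with a 4-aroyl-dihydrofuran-3-one.
- The furan-3-one ring comes from an oxa-Michael/Dieckmann annulation of methyl glycolate onto an aryl vinyl ketone, released in situ from a β-chloroethyl ketone.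
- Both aryl units come from one mono-methylated catechol. One is made by the glyoxylate formylation sequence, the other by acylation with 3-chloropropanoyl chloride.
- Ring order: the only non-aromatic ring is closed in Step 4 as a furan-3-one. Step 6 turns it into the butanolide without change of ring size, and both stereocentres are set there.

Assumption: the SMILES is read as (3S,4S), with benzyl and aroyl trans on the lactone. The ligand antipode that gives this series in Step 6 is fixed by a first screen, since both antipodes are accessible.

## Route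

Step 1
Reactants: 1 catechol (benzene-1,2-diol)
Product: 2 guaiacol (2-methoxyphenol)
Conditions: MeI (1.0 equiv), K2CO3 (1.0 equiv), acetone, reflux (1 used in 1.3-fold excess)
Reagents that add atoms: iodomethane, CI
Why: Williamson mono-O-methylation, in which one equivalent each of base and MeI with excess diol keeps the dimethyl ether minor and separable by base extraction.

Step 2
Reactants: 2 guaiacol, 3 glyoxylic acid
Product: 5 vanillin (4-hydroxy-3-methoxybenzaldehyde), via mandelic acid 4 (not isolated)
Conditions: (a) NaOH aq, 30 °C, 24 h; (b) air, CuSO4 (2 mol %), NaOH aq, 95 °C; then H2SO4 to pH 3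
Reagents that add atoms: none
Why: Para-selective hydroxyalkylation of the phenoxide by glyoxylate, followed by Cu-catalysed aerobic oxidative decarboxylation of the mandelate (the technical vanillin sequence), fixes the 4-hydroxy-3-methoxy pattern.

Step 3
Reactants: 2 guaiacol, 6 3-chloropropanoyl chloride
Product: 8 3-chloro-1-(4-hydroxy-3-methoxyphenyl)propan-1-one, via aryl ester 7 (not isolated)
Conditions: TfOH (neat), 0 °C to rt
Reagents that add atoms: none
Why: Friedel–Crafts acylation/Fries rearrangement in triflic acid, where reversible O-acylation funnels into the C-acyl phenol para to the free OH, the minor 5-acyl isomer is removed by crystallisation, and staying at or below rt avoids indanone closure.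

Step 4
Reactants: 8 3-chloro-1-(4-hydroxy-3-methoxyphenyl)propan-1-one, 9 methyl glycolate
Product: 12 4-(4-hydroxy-3-methoxybenzoyl)dihydrofuran-3(2H)-one, via aryl vinyl ketone 10 (not isolated), via ether ester 11 (not isolated)
Conditions: KOtBu (3.3 equiv), THF, −10 °C to rt; then 1 M HCl
Reagents that add atoms: none
Why: E1cB loss of HCl, oxa-Michael addition of the glycolate alkoxide and a 5-exo Dieckmann-type Claisen closure are pulled forward by deprotonation of the β-diketone product, and the new C4 centre is enolisable so it needs no control.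

Step 5
Reactants: 12 4-(4-hydroxy-3-methoxybenzoyl)dihydrofuran-3(2H)-one, 5 vanillin
Product: 15 (Z)-2-(4-hydroxy-3-methoxybenzylidene)-4-(4-hydroxy-3-methoxybenzoyl)dihydrofuran-3(2H)-one, via boron chelate 13 (not isolated), via benzylidene boron chelate 14 (not isolated)
Conditions: B2O3 (0.5 equiv), B(OnBu)3 (2 equiv), nBuNH2 (0.3 equiv), EtOAc, 75 °C; then 0.5 M HCl, 40 °C
Reagents that add atoms: none
Why: Boron-templated vinylogous Knoevenagel condensation (Pabon curcumin conditions), in which chelation blocks C4, acidifies the C2 methylene and tolerates free phenols, and the Z alkene (aryl syn to the ring oxygen) is the thermodynamic isomer as in aurones.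

Step 6
Reactants: 15 (Z)-2-(4-hydroxy-3-methoxybenzylidene)-4-(4-hydroxy-3-methoxybenzoyl)dihydrofuran-3(2H)-one
Product: 19 (3S,4S)-3-hydroxy-3-(4-hydroxy-3-methoxybenzyl)-4-(4-hydroxy-3-methoxybenzoyl)dihydrofuran-2(3H)-one, via methylene triketone 16 (not isolated), via hydroxymethyl triketone 17 (not isolated), via hemiketal 18 (not isolated)
Conditions: Sc(OTf)3 (10 mol %), C2-symmetric N,N'-dioxide bis(2,6-diisopropylanilide) ligand from (S)-pipecolic acid or its antipode (11 mol %), iPr2NEt (20 mol %), H2O (10 equiv), THF, 35 °C, Ar
Reagents that add atoms: water, O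
Why: Proposed new method: the amine opens the acidic 4-acylfuranone by retro-oxa-Michael loss of its diosphenolate oxygen (16), water re-adds to the alkylidene-1,3-dicarbonyl (17), the freed enolate ketonises at the benzylic carbon and the primary alcohol closes on the benzyl ketone to give hemiketal 18, whose two centres are both labile (ring–chain tautomerism at C2, enolisation at C4), so the chiral Sc(III) complex, chelating the C3 ketone/aroyl pair and raising the electrophilicity of C3, can funnel one hemiketal epimer through a suprafacial anionic 1,2-benzyl shift from C2 to C3 (C2 becomes the lactone carbonyl and the gain of ester resonance makes it irreversible), a dynamic kinetic resolution that forms the C3–CH2Ar bond and sets (3S), after which amine-mediated enolisation of the aryl ketone settles C4 as (4S) with the aroyl group trans to benzyl and hydrogen-bonded to the cis OH; the closest known reaction types are the benzilic ester rearrangement, saccharinic-acid formation from 1,2-dicarbonyl sugars and chiral-Lewis-acid-catalysed α-ketol rearrangements, none of which has been run as a hydrative, enantioselective benzyl shift on a furan-3-one.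

## Compound list

1 | catechol (benzene-1,2-diol) | Oc1ccccc1O | starting material
2 | guaiacol (2-methoxyphenol) | COc1ccccc1O | intermediate
3 | glyoxylic acid | O=CC(=O)O | starting material
4 | 4-hydroxy-3-methoxymandelic acid (racemic) | COc1cc(C(O)C(=O)O)ccc1O | intermediate
5 | vanillin | COc1cc(C=O)ccc1O | intermediate
6 | 3-chloropropanoyl chloride | O=C(Cl)CCCl | starting material
7 | 2-methoxyphenyl 3-chloropropanoate | COc1ccccc1OC(=O)CCCl | intermediate
8 | 3-chloro-1-(4-hydroxy-3-methoxyphenyl)propan-1-one | COc1cc(C(=O)CCCl)ccc1O | intermediate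
9 | methyl glycolate | COC(=O)CO | starting material
10 | 1-(4-hydroxy-3-methoxyphenyl)prop-2-en-1-one | COc1cc(C(=O)C=C)ccc1O | intermediate
11 | methyl 2-[3-(4-hydroxy-3-methoxyphenyl)-3-oxopropoxy]acetate | COC(=O)COCCC(=O)c1ccc(O)c(OC)c1 | intermediate
12 | 4-(4-hydroxy-3-methoxybenzoyl)dihydrofuran-3(2H)-one (racemic, enolisable) | O=C1COCC1C(=O)c1ccc(O)c(OC)c1 | intermediate
13 | di-n-butoxyboron chelate of 12 | CCCCO[B-]1(OCCCC)OC(c2ccc(O)c(OC)c2)=C2COCC2=[O+]1 | intermediate
14 | di-n-butoxyboron chelate of 15 | CCCCO[B-]1(OCCCC)OC(c2ccc(O)c(OC)c2)=C2CO/C(=C\c3ccc(O)c(OC)c3)C2=[O+]1 | intermediate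
15 | (Z)-2-(4-hydroxy-3-methoxybenzylidene)-4-(4-hydroxy-3-methoxybenzoyl)dihydrofuran-3(2H)-one (C4 labile) | COc1cc(/C=C2\OCC(C(=O)c3ccc(O)c(OC)c3)C2=O)ccc1O | intermediate
16 | 4-hydroxy-1,5-bis(4-hydroxy-3-methoxyphenyl)-2-methylenepent-4-ene-1,3-dione | COc1cc(C=C(O)C(=O)C(=C)C(=O)c2ccc(O)c(OC)c2)ccc1O | intermediate
17 | 2-(hydroxymethyl)-1,5-bis(4-hydroxy-3-methoxyphenyl)pentane-1,3,4-trione | COc1cc(CC(=O)C(=O)C(CO)C(=O)c2ccc(O)c(OC)c2)ccc1O | intermediate
18 | 2-hydroxy-2-(4-hydroxy-3-methoxybenzyl)-4-(4-hydroxy-3-methoxybenzoyl)dihydrofuran-3(2H)-one (interconverting stereoisomers) | COc1cc(CC2(O)OCC(C(=O)c3ccc(O)c(OC)c3)C2=O)ccc1O | intermediate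
19 | (3S,4S)-3-hydroxy-3-(4-hydroxy-3-methoxybenzyl)-4-(4-hydroxy-3-methoxybenzoyl)dihydrofuran-2(3H)-one | COc1cc(C[C@@]2(O)C(=O)OC[C@@H]2C(=O)c2ccc(O)c(OC)c2)ccc1O | target

## Step count and risks

Total steps: 6. Longest linear sequence: 5 (1 → 2 → 8 → 12 → 15 → 19).

**Step 6 (the proposed new step).**
- Water uptake may stall.
- The enolised β-diketone may be a resting state that slows the shift.
- Loss of formaldehyde or aromatisation to a 3-hydroxyfuran may compete.
- The amine alone may cause a racemic background reaction.
- Retro-aldol of the product could erode ee.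

The fallback uses known chemistry and trades catalysis for resolution. It sets out from 15 and comes back at 19. The α-alkoxy-enone of 15 is hydrolysed with 1 M HCl in THF (classical diosphenol-ether hydrolysis) and hemiketal 18 is isolated. Treatment of 18 with aqueous Ca(OH)2 under benzilic/saccharinic-acid conditions, then acidification to re-lactonise, gives 19 together with its mirror image, (3R,4R)-3-hydroxy-3-(4-hydroxy-3-methoxybenzyl)-4-(4-hydroxy-3-methoxybenzoyl)dihydrofuran-2(3H)-one F1. The two are separated on a preparative chiral stationary phase.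

**Step 4.**
- The substrate carries a phenoxide, which weakens the Michael acceptor and lowers the acidity of the ketone α-CH2.
- The vinyl ketone can polymerise.

The fallback removes the phenoxide from the problem. It sets out from 8 and comes back at 12. BnBr and K2CO3 in DMF benzylate the phenol and eliminate HCl at the same time, giving 1-[4-(benzyloxy)-3-methoxyphenyl]prop-2-en-1-one F2. NaH-mediated annulation with 9 in THF gives 4-[4-(benzyloxy)-3-methoxybenzoyl]dihydrofuran-3(2H)-one F3. Hydrogenolysis (H2, Pd/C, EtOAc) then returns 12.

**Step 3.**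
- Acylation para to OMe may compete with acylation para to OH.
- The β-chloro ketone is acid-sensitive.

The fallback takes the regiochemistry from the aldehyde instead of from an acylation. It sets out from 5 and comes back at 10. Vinylmagnesium bromide (2.2 equiv, THF, 0 °C) adds to 5 to give 1-(4-hydroxy-3-methoxyphenyl)prop-2-en-1-ol F4. MnO2 in CH2Cl2 oxidises this to enone 10, which is fed at once into Step 4 with one equivalent less base.

## Further compounds

F1 | step 6 | (3R,4R)-3-hydroxy-3-(4-hydroxy-3-methoxybenzyl)-4-(4-hydroxy-3-methoxybenzoyl)dihydrofuran-2(3H)-one | COc1cc(C[C@]2(O)C(=O)OC[C@H]2C(=O)c2ccc(O)c(OC)c2)ccc1O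
F2 | step 4 | 1-[4-(benzyloxy)-3-methoxyphenyl]prop-2-en-1-one | COc1cc(C(=O)C=C)ccc1OCc1ccccc1
F3 | step 4 | 4-[4-(benzyloxy)-3-methoxybenzoyl]dihydrofuran-3(2H)-one | O=C1COCC1C(=O)c1ccc(OCc2ccccc2)c(OC)c1
F4 | step 3 | 1-(4-hydroxy-3-methoxyphenyl)prop-2-en-1-ol | COc1cc(C(O)C=C)ccc1O
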